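The 3 questions came down to one number per flask, the fraction y of the charge standing as J at the asked time, and I reckoned it by asking first for the end state and then for the approach to it.

| flask | G | remark | time |
|---|---|---|---|
| winter | 7.500 × 10⁻⁵ M | run made earlier |  |
| noon | 1.9 × 10⁻⁴ M | run made earlier |  |
| autumn | 6.7 × 10⁻⁴ M | run made earlier |  |
| Saturday's | 4.0 × 10⁻⁴ M |  | 2.5 min |
| Wednesday's | 1.0 × 10⁻⁴ M |  | 2.5 min |
| Sunday's | 6.0 × 10⁻⁴ M |  | 2.5 min |
| Tuesday's | 6.0 × 10⁻⁵ M |  | 2.5 min |
| Friday's | 2.0 × 10⁻⁴ M |  | 2.5 min |

| run | time / s | J / % | G / % |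
|---|---|---|---|
| winter | 10.0 | 4.4 | 70.7 |
| winter | 25.0 | 18.7 | 40.4 |
| winter | 50.0 | 42.6 | 14.5 |
| winter | 80.0 | 60.3 | 4.1 |
| winter | 120 | 72.1 | 0.8 |
| noon | 20.0 | 11.4 | 47.9 |
| noon | 40.0 | 28.6 | 19.3 |
| noon | 60.0 | 42.9 | 7.2 |
| noon | 80.0 | 51.8 | 2.8 |
| noon | 120 | 60.6 | 0.8 |
| autumn | 10.0 | 3.1 | 69.4 |
| autumn | 15.0 | 5.2 | 55.8 |
| autumn | 30.0 | 14.3 | 26.9 |
| autumn | 60.0 | 28.3 | 3.0 |
| autumn | 120 | 42.0 | 0.3 |

(readings scatter by 0.5 percentage points)

- the flasks put in order of amount of J, in percent of the G charged, best first, at 2.5 min (Saturday's / Wednesday's / Sunday's / Tuesday's / Friday's)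
- the amount of J, in percent of the G charged of the flask you put first, at 2.5 min
- the amount of J, in percent of the G charged of the flask you put last, at 2.5 min



Suppose no J ever met a G: then y ends at 1; suppose instead that each J, once made, were taken at once by a G: then y ends at 0. The real flasks lay between, and the ratio of what is not J to what is J, (1 − y)/y, spans that gap from zero to infinity. At 120 s it read 0.387 in the winter run and 1.38 in the autumn run, so I defined the loading exponent, the power with which this ratio grows with the charge, and read 0.581. The noon run, which I had not used, then came out at 60.1% against its reading of 60.6%.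

The approach came next. In the noon run G was down to 0.8%, yet J was still rising, its pace falling to half within 30.0 s. For the last 30.0 s I therefore allowed half the latest pace, a gain of 3.3 percentage points, and stretched every flask by the factor 1.05. That put Tuesday's at 78.7% and Sunday's at 45.9%, in the order of rising charge.

The forecast, reached by its own interpolation, was Tuesday's > Wednesday's > Friday's > Saturday's > Sunday's, with 79% first and 46% last, on the ground that “J yield falls as loading rises, which points to a higher-order loss of the intermediate”.

The flasks gave Tuesday's > Wednesday's > Friday's > Saturday's > Sunday's, from 77.1% down to 45.3%.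

    G → E (k = 0.0320 s⁻¹)
    E → J (k = 0.0350 s⁻¹)
    G ⇌ Z (K = 2.20, k = 0.00290 s⁻¹)
    G + J → X (k = 230 M⁻¹ s⁻¹)
    J → Q (k = 9.70 × 10⁻⁶ s⁻¹)

Between Tuesday's and Sunday's the ratio of not-J to J grew with the charge to the power 0.608, against the 0.581 I had read. In Tuesday's the pseudo-first-order half-life of J by G + J → X was 1.6 min at 0.304 min, shorter than the time of reading, but 3.6 h at 2.50 min, longer than that time. For the neighbour of Tuesday's charged with 1.5 × 10⁻⁵ M of G, the exponent gave 91.5%. That flask gave 85.6%, less than reckoned, with 6.97% of its charge standing as Z.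

Readings and results are calculated on assumed constants.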